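**Plan**
1. Retrosynthetic cuts, in order: C4=C5 (ring-closing metathesis), the C1–O–C10 oxirane oxygen (Sharpless epoxidation of the C14 allylic alcohol), O–C6 of the lactone, C7–C8 (Nozaki–Hiyama–Kishi allylation), C1=C10 (Still–Gennari olefination).
2. Forward: a ten-carbon aldehyde (C8–C10, C1–C4, C14, C15) and a dienoate bromide (C5–C7, C11–C13 and one sacrificial methyl carbon) are joined at C7–C8. The five-membered lactone ring (O, C6, C7, C11, C12) is closed next, then the oxirane, and the ten-membered carbocycle last.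
3. Enabling feature: C6 is the γ-carbon of the C12 acrylic acid and is allylic to C4=C5 in the target. It can therefore be carried without oxygen as the inner carbon of a C5=C6 propenyl π bond. The acid oxygen is delivered to it 5-exo while the double bond moves outward to a vinyl group, which is the handle needed to close C4=C5.
4. This follows the presumed biosynthetic order: oxygen at C8 first, then oxidative 6,12-lactone closure on an unoxygenated C6. The 6,12- versus 8,12-olide question does not arise, because O8 is already acylated.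
5. Stereochemistry: C7 and C8 come from a ligand-controlled, syn-selective chromium allylation. C6 comes from C7 in the key step (trans). C1 and C10 come from L-(+)-diethyl tartrate. The 1(10) geometry comes from the Still–Gennari step and the 4Z geometry from ring constraint in the metathesis.

Key step: step 13

Locants: C1–C15 are the germacrane locants of the target (carbocycle C1–C10; C11–C13 = acrylate unit on C7; C14 = CH2OH on C10; C15 = CH3 on C4). They are used for all intermediates.

Assumption: the (S,S)-carbazole bis(oxazoline) ligand is taken to send the allylchromium reagent to the Si face of the C8 aldehyde. If the sense proves opposite, the (R,R)-ligand is used with no other change.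

Step 1
Reactants: 1 methyl 2-[bis(2,2,2-trifluoroethoxy)phosphoryl]acetate; 2 tert-butyl(2-iodoethoxy)dimethylsilane
Product: 3 methyl 2-[bis(2,2,2-trifluoroethoxy)phosphoryl]-4-(tert-butyldimethylsilyloxy)butanoate (racemic)
Conditions: NaH, DMF, 0 °C to rt
Reagents that add atoms: none
Why: SN2 C-alkylation of the stabilised phosphonoacetate anion by a primary iodide brings in C9 and C8, and the new centre is lost again in step 3.

Step 2
Reactants: 4 ethyl 4-methylpent-4-enoate
Product: 5 4-methylpent-4-enal
Conditions: iBu2AlH (1.05 equiv), CH2Cl2, −78 °C; aqueous potassium sodium tartrate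
Reagents that add atoms: none
Why: Partial ester reduction stops at the tetrahedral aluminate at low temperature and should release the aldehyde only on work-up, with the isolated olefin untouched.

Step 3
Reactants: 3 phosphonate; 5 4-methylpent-4-enal
Product: 6 methyl (Z)-2-[2-(tert-butyldimethylsilyloxy)ethyl]-6-methylhepta-2,6-dienoate
Conditions: KN(SiMe3)2, 18-crown-6, THF, −78 °C
Reagents that add atoms: none
Why: In the Still–Gennari olefination the electron-poor trifluoroethyl phosphonate eliminates under kinetic control, so the ester carbon C14 should end up cis to C2, which is the 1(10) geometry with C2 trans to C9.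

Step 4
Reactants: 6 Z-enoate
Product: 7 (Z)-2-[2-(tert-butyldimethylsilyloxy)ethyl]-6-methylhepta-2,6-dien-1-ol
Conditions: iBu2AlH (2.3 equiv), CH2Cl2, −78 to −20 °C; aqueous potassium sodium tartrate
Reagents that add atoms: none
Why: 1,2-Reduction of the enoate by the aluminium hydride should give the C14 allylic alcohol with the olefin geometry and the silyl ether kept.

Step 5
Reactants: 7 allylic alcohol
Product: 8 tert-butyl{[(Z)-2-[2-(tert-butyldimethylsilyloxy)ethyl]-6-methylhepta-2,6-dienyl]oxy}diphenylsilane
Conditions: tBuPh2SiCl, imidazole, CH2Cl2, rt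
Reagents that add atoms: tert-butyl(chloro)diphenylsilane, CC(C)(C)[Si](Cl)(c1ccccc1)c1ccccc1
Why: Imidazole-promoted silylation puts an acid-robust group on O14, which must outlast the removal of the other silyl ether and steps 7–13.

Step 6
Reactants: 8 bis-silyl ether
Product: 9 (Z)-3-[(tert-butyldiphenylsilyloxy)methyl]-7-methylocta-3,7-dien-1-ol
Conditions: camphorsulfonic acid (10 mol %), MeOH–CH2Cl2, 0 °C
Reagents that add atoms: none
Why: Acid-catalysed methanolysis should remove the far more labile primary tert-butyldimethylsilyl ether and leave the tert-butyldiphenylsilyl ether in place (selective desilylation).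

Step 7
Reactants: 9 homoallylic alcohol
Product: 10 (Z)-3-[(tert-butyldiphenylsilyloxy)methyl]-7-methylocta-3,7-dienal
Conditions: Dess–Martin periodinane, CH2Cl2, 0 °C to rt; used at once
Reagents that add atoms: none
Why: The Dess–Martin oxidation runs without base, so the β,γ-double bond should not move into conjugation with the new C8 aldehyde.

Step 8
Reactants: 11 tert-butyl acrylate; 12 (E)-but-2-enal
Product: 13 tert-butyl (E)-3-hydroxy-2-methylidenehex-4-enoate (racemic)
Conditions: DABCO, 1,4-dioxane–H2O, rt
Reagents that add atoms: none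
Why: The Morita–Baylis–Hillman reaction joins C11 to C7 by 1,2-addition to the enal, and the carbinol centre is erased in step 9.

Step 9
Reactants: 13 Baylis–Hillman alcohol
Product: 14 tert-butyl (2Z,4E)-2-(bromomethyl)hexa-2,4-dienoate
Conditions: N-bromosuccinimide, Me2S, CH2Cl2, 0 °C to rt
Reagents that add atoms: N-bromosuccinimide, O=C1CCC(=O)N1Br
Why: The alkoxysulfonium salt made under Corey–Kim-type conditions is opened by bromide in the SN2′ sense to the conjugated primary bromide, under neutral conditions that spare the tert-butyl ester.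

Step 10
Reactants: 10 aldehyde; 14 dienoate bromide
Product: 16 tert-butyl (3R,4R,6Z)-6-[(tert-butyldiphenylsilyloxy)methyl]-4-hydroxy-10-methyl-2-methylidene-3-[(E)-prop-1-enyl]undeca-6,10-dienoate, via trimethylsilyl ether 15 (not isolated)
Conditions: CrCl2 (10 mol %), 1,8-bis[(S)-4-isopropyl-4,5-dihydrooxazol-2-yl]-3,6-diphenyl-9H-carbazole (12 mol %), iPr2NEt (30 mol %), Mn powder, Me3SiCl, THF, 0 °C to rt; then 1 M HCl, THF, 0 °C
Reagents that add atoms: chlorotrimethylsilane, C[Si](C)(C)Cl (its silyl group stays only in 15)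
Why: In this catalytic asymmetric Nozaki–Hiyama–Kishi 2-(alkoxycarbonyl)allylation the equilibrating allylchromium species holds C6 cis to CH2Cr and should react at its γ-carbon C7 through a closed chair to the syn 7R,8R pair, while the ligand selects the Si face of the aldehyde and the bulky tert-butyl ester keeps O8 from lactonising.

Step 11
Reactants: 16 homoallylic alcohol
Product: 17 tert-butyl (3R,4R,6Z)-6-[(tert-butyldiphenylsilyloxy)methyl]-10-methyl-2-methylidene-4-(2-methylpropanoyloxy)-3-[(E)-prop-1-enyl]undeca-6,10-dienoate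
Conditions: (iPrCO)2O, DMAP (cat.), pyridine, CH2Cl2, 0 °C to rt
Reagents that add atoms: 2-methylpropanoic anhydride, CC(C)C(=O)OC(=O)C(C)C
Why: DMAP-catalysed acylation installs the final C8 ester with retention and takes O8 out of play as a lactone partner.

Step 12
Reactants: 17 tert-butyl ester
Product: 19 (3R,4R,6Z)-6-[(tert-butyldiphenylsilyloxy)methyl]-10-methyl-2-methylidene-4-(2-methylpropanoyloxy)-3-[(E)-prop-1-enyl]undeca-6,10-dienoic acid, via trimethylsilyl ester 18 (not isolated)
Conditions: Me3SiOTf, 2,6-lutidine, CH2Cl2, 0 °C; then pH 5 phosphate buffer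
Reagents that add atoms: trimethylsilyl trifluoromethanesulfonate, C[Si](C)(C)OS(=O)(=O)C(F)(F)F (its silyl group stays only in 18)
Why: Silyl-triflate cleavage of the tert-butyl ester loses isobutene in a buffered, proton-poor medium, so the 1,1-disubstituted olefin, the silyl ether and the isobutyrate should survive.

Step 13
Reactants: 19 dienoic acid
Product: 20 (1R,3Z)-3-[(tert-butyldiphenylsilyloxy)methyl]-1-[(2R,3R)-2-ethenyl-4-methylidene-5-oxooxolan-3-yl]-7-methylocta-3,7-dienyl 2-methylpropanoate
Conditions: Pd(OAc)2 (10 mol %), NaOAc, O2 (1 atm), DMSO, 25 to 40 °C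
Reagents that add atoms: none
Why: The carboxylate of 19 binds divalent palladium, the metal coordinates the C5=C6 π bond, and oxypalladation joins the acid oxygen to C6 while C5 becomes a σ-alkylpalladium centre; β-hydride elimination toward the methyl group then releases the vinyl lactone, and O2 in DMSO returns the palladium hydride to Pd(OAc)2. The closest known reaction type is the aerobic Pd(OAc)2/DMSO oxidative (Wacker-type) cyclisation of 4-alkenoic acids to γ-alkenyl-γ-butyrolactones. The one ring closed is the five-membered lactone (O, C6, C7, C11, C12), in the 5-exo-trig mode. The new stereocentre C6 is controlled by C7: in the rotamer of least allylic strain H7 lies in the olefin plane, C11 with its carboxylate stands over one face and the large C8 branch over the other, so O6 and C8 should end up on opposite sides of the new ring (6R, trans), an outcome that reversible oxypalladation should reinforce. Site selectivity is needed among four olefins and two conceivable lactones: only C5=C6 lies at five-ring distance from the carboxyl group, the C1=C10 and C4 olefins could only give rings of seven or more members, and O8 is already an isobutyrate, so no 8,12-olide can form. Elimination must run away from the C–O bond, which the anti relation of palladium and H6 and the three freely rotating methyl hydrogens should secure.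

Step 14
Reactants: 20 silyl-protected vinyl lactone
Product: 21 (1R,3Z)-1-[(2R,3R)-2-ethenyl-4-methylidene-5-oxooxolan-3-yl]-3-(hydroxymethyl)-7-methylocta-3,7-dienyl 2-methylpropanoate
Conditions: HF·pyridine, pyridine–THF, 0 °C to rt
Reagents that add atoms: none
Why: Buffered fluoride desilylation frees the C14 alcohol without the basic conditions that would add to the α-methylene lactone or cleave the ester.

Step 15
Reactants: 21 allylic alcohol
Product: 22 (1R)-1-[(2R,3R)-2-ethenyl-4-methylidene-5-oxooxolan-3-yl]-2-[(2S,3R)-2-(hydroxymethyl)-3-(3-methylbut-3-enyl)oxiran-2-yl]ethyl 2-methylpropanoate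
Conditions: Ti(OiPr)4, L-(+)-diethyl tartrate, tBuOOH, 4 Å molecular sieves, CH2Cl2, −20 °C; aqueous FeSO4–tartaric acid work-up
Reagents that add atoms: tert-butyl hydroperoxide, CC(C)(C)OO
Why: The Sharpless asymmetric epoxidation touches only the olefin that carries the CH2OH group, and L-(+)-tartrate should deliver oxygen to the face that gives 10S,1R (reagent control), while the olefin geometry fixes C2 trans to C9 on the oxirane; removing this olefin also blocks a six-membered-ring metathesis pathway in step 16.

Step 16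
Reactants: 22 epoxy alcohol diene
Product: 23 (1R,4Z,6R,7R,8R,10S)-1,10-epoxy-14-hydroxy-8-(2-methylpropanoyloxy)germacra-4,11(13)-dien-12,6-olide (target)
Conditions: second-generation Hoveyda–Grubbs catalyst RuCl2(H2IMes)(=CH-C6H4-2-OiPr) (added in portions), 1,4-benzoquinone (cat.), toluene (0.5 mM), 80 to 110 °C, argon sparge
Reagents that add atoms: none
Why: In the ring-closing metathesis ruthenium loads on the C5 vinyl group and closes on the C4 isopropenyl group with loss of ethene, the ten-membered ring allows only the 4Z trisubstituted olefin, the same C4=C5 closure is known in the related furanoheliangolide series, and the electron-poor C11=C13 olefin, the oxirane and the free alcohol are tolerated by the catalyst.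

**Compound list**
1 | methyl 2-[bis(2,2,2-trifluoroethoxy)phosphoryl]acetate | COC(=O)CP(=O)(OCC(F)(F)F)OCC(F)(F)F | starting material
2 | tert-butyl(2-iodoethoxy)dimethylsilane | CC(C)(C)[Si](C)(C)OCCI | starting material
3 | methyl 2-[bis(2,2,2-trifluoroethoxy)phosphoryl]-4-(tert-butyldimethylsilyloxy)butanoate (racemic) | COC(=O)C(CCO[Si](C)(C)C(C)(C)C)P(=O)(OCC(F)(F)F)OCC(F)(F)F | intermediate
4 | ethyl 4-methylpent-4-enoate | CCOC(=O)CCC(C)=C | starting material
5 | 4-methylpent-4-enal | O=CCCC(C)=C | intermediate
6 | methyl (Z)-2-[2-(tert-butyldimethylsilyloxy)ethyl]-6-methylhepta-2,6-dienoate | CC(C)(C)[Si](C)(C)OCC/C(C(=O)OC)=C/CCC(C)=C | intermediate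
7 | (Z)-2-[2-(tert-butyldimethylsilyloxy)ethyl]-6-methylhepta-2,6-dien-1-ol | CC(C)(C)[Si](C)(C)OCC/C(CO)=C/CCC(C)=C | intermediate
8 | tert-butyl{[(Z)-2-[2-(tert-butyldimethylsilyloxy)ethyl]-6-methylhepta-2,6-dienyl]oxy}diphenylsilane | CC(C)(C)[Si](C)(C)OCC/C(CO[Si](c1ccccc1)(c1ccccc1)C(C)(C)C)=C/CCC(C)=C | intermediate
9 | (Z)-3-[(tert-butyldiphenylsilyloxy)methyl]-7-methylocta-3,7-dien-1-ol | OCC/C(CO[Si](c1ccccc1)(c1ccccc1)C(C)(C)C)=C/CCC(C)=C | intermediate
10 | (Z)-3-[(tert-butyldiphenylsilyloxy)methyl]-7-methylocta-3,7-dienal | O=CC/C(CO[Si](c1ccccc1)(c1ccccc1)C(C)(C)C)=C/CCC(C)=C | intermediate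
11 | tert-butyl acrylate | C=CC(=O)OC(C)(C)C | starting material
12 | (E)-but-2-enal | C/C=C/C=O | starting material
13 | tert-butyl (E)-3-hydroxy-2-methylidenehex-4-enoate (racemic) | C/C=C/C(O)C(=C)C(=O)OC(C)(C)C | intermediate
14 | tert-butyl (2Z,4E)-2-(bromomethyl)hexa-2,4-dienoate | C/C=C/C=C(\CBr)C(=O)OC(C)(C)C | intermediate
15 | trimethylsilyl ether of 16 (7R,8R) | C=C(C(=O)OC(C)(C)C)[C@@H](/C=C/C)[C@H](O[Si](C)(C)C)C/C(CO[Si](c1ccccc1)(c1ccccc1)C(C)(C)C)=C/CCC(C)=C | intermediate
16 | tert-butyl (3R,4R,6Z)-6-[(tert-butyldiphenylsilyloxy)methyl]-4-hydroxy-10-methyl-2-methylidene-3-[(E)-prop-1-enyl]undeca-6,10-dienoate | C=C(C(=O)OC(C)(C)C)[C@@H](/C=C/C)[C@H](O)C/C(CO[Si](c1ccccc1)(c1ccccc1)C(C)(C)C)=C/CCC(C)=C | intermediate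
17 | tert-butyl (3R,4R,6Z)-6-[(tert-butyldiphenylsilyloxy)methyl]-10-methyl-2-methylidene-4-(2-methylpropanoyloxy)-3-[(E)-prop-1-enyl]undeca-6,10-dienoate | C=C(C(=O)OC(C)(C)C)[C@@H](/C=C/C)[C@H](OC(=O)C(C)C)C/C(CO[Si](c1ccccc1)(c1ccccc1)C(C)(C)C)=C/CCC(C)=C | intermediate
18 | trimethylsilyl ester of 19 | C=C(C(=O)O[Si](C)(C)C)[C@@H](/C=C/C)[C@H](OC(=O)C(C)C)C/C(CO[Si](c1ccccc1)(c1ccccc1)C(C)(C)C)=C/CCC(C)=C | intermediate
19 | (3R,4R,6Z)-6-[(tert-butyldiphenylsilyloxy)methyl]-10-methyl-2-methylidene-4-(2-methylpropanoyloxy)-3-[(E)-prop-1-enyl]undeca-6,10-dienoic acid | C=C(C(=O)O)[C@@H](/C=C/C)[C@H](OC(=O)C(C)C)C/C(CO[Si](c1ccccc1)(c1ccccc1)C(C)(C)C)=C/CCC(C)=C | intermediate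
20 | (1R,3Z)-3-[(tert-butyldiphenylsilyloxy)methyl]-1-[(2R,3R)-2-ethenyl-4-methylidene-5-oxooxolan-3-yl]-7-methylocta-3,7-dienyl 2-methylpropanoate | C=C1C(=O)O[C@H](C=C)[C@H]1[C@H](OC(=O)C(C)C)C/C(CO[Si](c1ccccc1)(c1ccccc1)C(C)(C)C)=C/CCC(C)=C | intermediate
21 | (1R,3Z)-1-[(2R,3R)-2-ethenyl-4-methylidene-5-oxooxolan-3-yl]-3-(hydroxymethyl)-7-methylocta-3,7-dienyl 2-methylpropanoate | C=C1C(=O)O[C@H](C=C)[C@H]1[C@H](OC(=O)C(C)C)C/C(CO)=C/CCC(C)=C | intermediate
22 | (1R)-1-[(2R,3R)-2-ethenyl-4-methylidene-5-oxooxolan-3-yl]-2-[(2S,3R)-2-(hydroxymethyl)-3-(3-methylbut-3-enyl)oxiran-2-yl]ethyl 2-methylpropanoate | C=C1C(=O)O[C@H](C=C)[C@H]1[C@H](OC(=O)C(C)C)C[C@@]2(CO)O[C@@H]2CCC(C)=C | intermediate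
23 | (1R,4Z,6R,7R,8R,10S)-1,10-epoxy-14-hydroxy-8-(2-methylpropanoyloxy)germacra-4,11(13)-dien-12,6-olide | C=C1C(=O)O[C@@H]2/C=C(/C)CC[C@H]3O[C@]3(CO)C[C@@H](OC(=O)C(C)C)[C@@H]12 | target

Total step count: 16. Longest linear sequence: 13 (steps 1, 3–7, 10–16).

**Steps most likely to fail**

Step 16.
- What may go wrong: intermolecular metathesis of the vinyl group (oligomerisation) may outrun attack on the 1,1-disubstituted olefin. The strained product may also be reopened by ruthenium methylidene.
- The fallback sets out from 22 and returns at 23. It replaces the reversible olefin–olefin closure by an irreversible alkylidene–carbonyl olefination.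
- Silylation of 22 (Et3SiCl, imidazole, CH2Cl2) should give the triethylsilyl ether F1.
- Lemieux–Johnson cleavage (OsO4 cat., NaIO4, 2,6-lutidine, dioxane–water) of its only electron-rich olefin should pass through the diol F2 to the methyl ketone F3.
- One equivalent of Mo(=CHCMe2Ph)(=N-2,6-iPr2C6H3)[OCMe(CF3)2]2 in dilute benzene at rt should exchange with the vinyl group to the C5 molybdenum alkylidene F4. This olefinates the C4 ketone within the molecule to the triethylsilyl ether of the target F5.
- HF·pyridine then gives 23.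

Step 13.
- What may go wrong: facial discrimination at C6 may be weak, which would build up cis-lactone. Palladium hydride may also walk the skipped diene of 19 into conjugation.
- The fallback sets out from 19 and returns at 20. It uses stoichiometric, strictly anti/syn selenium chemistry.
- N-(Phenylselanyl)phthalimide with catalytic camphorsulfonic acid in CH2Cl2 forms seleniranium ions reversibly on all electron-rich olefins. Only the one on C5=C6 has a carboxyl group at 5-exo distance. Under these equilibrating conditions the trans phenylselanyl lactone F6 should collect.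
- H2O2 and pyridine in THF should give the selenoxide F7. Its syn elimination runs away from the C6–O bond, toward the methyl group, to 20.

Step 10.
- What may go wrong: the pentadienylchromium species may attack through its ε-carbon C5. Face selectivity on the unbranched aldehyde may be low. The β,γ-double bond of 10 may drift into conjugation.
- The fallback sets out from 14 and 10 and returns at 16. It uses a configurationally fixed boron reagent in place of the equilibrating chromium species.
- Bromide 14 with B2pin2 and Pd2(dba)3 (cat.) in toluene should give the allylboronate F8.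
- F8 should add to 10 under catalysis by 3,3′-bis(2,4,6-triisopropylphenyl)-1,1′-binaphthyl-2,2′-diyl hydrogen phosphate in toluene at −30 °C. The closed chair with C6 cis to CH2B gives the syn adduct at C7, and the enantiomer of the acid is chosen for Si-face attack. The product is the pinacol borate F9.
- Aqueous work-up of F9 gives 16.

**Further compounds**
F1 | step 16 | triethylsilyl ether of 22 | C=C1C(=O)O[C@H](C=C)[C@H]1[C@H](OC(=O)C(C)C)C[C@@]2(CO[Si](CC)(CC)CC)O[C@@H]2CCC(C)=C
F2 | step 16 | 1,2-diol from the isopropenyl group of F1 (epimers at C4) | C=C1C(=O)O[C@H](C=C)[C@H]1[C@H](OC(=O)C(C)C)C[C@@]2(CO[Si](CC)(CC)CC)O[C@@H]2CCC(C)(O)CO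
F3 | step 16 | C4 methyl ketone | C=C1C(=O)O[C@H](C=C)[C@H]1[C@H](OC(=O)C(C)C)C[C@@]2(CO[Si](CC)(CC)CC)O[C@@H]2CCC(C)=O
F4 | step 16 | C5 molybdenum alkylidene of F3 | C=C1C(=O)O[C@H](C=[Mo](=Nc3c(C(C)C)cccc3C(C)C)(OC(C)(C(F)(F)F)C(F)(F)F)OC(C)(C(F)(F)F)C(F)(F)F)[C@H]1[C@H](OC(=O)C(C)C)C[C@@]2(CO[Si](CC)(CC)CC)O[C@@H]2CCC(C)=O
F5 | step 16 | triethylsilyl ether of 23 | C=C1C(=O)O[C@@H]2/C=C(/C)CC[C@H]3O[C@]3(CO[Si](CC)(CC)CC)C[C@@H](OC(=O)C(C)C)[C@@H]12
F6 | step 13 | trans lactone with a (1R)-1-(phenylselanyl)ethyl group on C6 | C=C1C(=O)O[C@H]([C@@H](C)[Se]c2ccccc2)[C@H]1[C@H](OC(=O)C(C)C)C/C(CO[Si](c1ccccc1)(c1ccccc1)C(C)(C)C)=C/CCC(C)=C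
F7 | step 13 | selenoxide of F6 | C=C1C(=O)O[C@H]([C@@H](C)[Se](=O)c2ccccc2)[C@H]1[C@H](OC(=O)C(C)C)C/C(CO[Si](c1ccccc1)(c1ccccc1)C(C)(C)C)=C/CCC(C)=C
F8 | step 10 | tert-butyl (2E,4E)-2-[(4,4,5,5-tetramethyl-1,3,2-dioxaborolan-2-yl)methyl]hexa-2,4-dienoate | C/C=C/C=C(\CB1OC(C)(C)C(C)(C)O1)C(=O)OC(C)(C)C
F9 | step 10 | pinacol borate (O8–B) of 16 | C=C(C(=O)OC(C)(C)C)[C@@H](/C=C/C)[C@H](OB1OC(C)(C)C(C)(C)O1)C/C(CO[Si](c2ccccc2)(c2ccccc2)C(C)(C)C)=C/CCC(C)=C
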